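**Retrosynthetic overview**
- C6–C7 (sp–sp): target ⇒ 2-(heptadec-16-yn-1-yl)furan + hex-5-ynoic acid, joined last by oxidative heterocoupling.
- C8–C9 (sp–sp3): the terminal alkyne ⇒ acetylide displacement on the tosylate of 15-(furan-2-yl)pentadecan-1-ol.
- Furan O–C5 (the only ring, closed early in step 2): cycloisomerisation of an ω-hydroxy but-2-ynyl ketone; the ketone oxygen becomes the ring oxygen.
- Ynone ⇒ hexadecanolide + propynyl anion; the lactone carbonyl carbon becomes furan C2 and its fifteen CH2 groups become C9–C23.

Assumption: the target has no stereocentre (it is achiral), so no stereocontrol is needed.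

**Route**

Step 1
Reactants: 1 hexadecanolide (oxacycloheptadecan-2-one); 2 1-propynyllithium
Product: 3 19-hydroxynonadec-2-yn-4-one
Conditions: 2 (1.5 equiv), BF3·OEt2 (1.5 equiv), THF, −78 °C, 1 h; aq. NH4Cl at −78 °C
Reagents that add atoms: none
Why: Yamaguchi-type BF3-mediated acyl substitution, in which the alkynyl–BF3 reagent adds once to the lactone carbonyl and the boron-bound tetrahedral alkoxide does not collapse until the cold quench, so the ynone cannot be attacked a second time.

Step 2
Reactants: 3 19-hydroxynonadec-2-yn-4-one
Product: 5 15-(furan-2-yl)pentadecan-1-ol, via allenyl ketone 4 (not isolated)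
Conditions: LAuCl (5 mol %), NaBArF4 (5 mol %), L = biphenyl-2-yl-di(1-adamantyl)phosphine carrying a pendant 3′-tertiary amine, 4 Å MS, DCE (0.05 M), rt → 40 °C
Reagents that add atoms: none
Why: Proposed new method: base-free gold relay cycloisomerisation of an aliphatic but-2-ynyl ketone to a 2-monosubstituted furan — the pendant amine removes a γ-methyl proton of the gold-bound ynone (acidified by the ketone), protodeauration gives terminal allenyl ketone 4, and the same cationic gold activates the allene terminus for 5-endo attack by the carbonyl oxygen (the new O–C5 bond), with proton loss and protodeauration giving the furan; the neutral, dilute, room-temperature conditions are chosen so that the free primary alcohol does not undergo the oxa-Michael addition that an amine base at 100 °C would favour; the closest known reaction types are the Cu(I)/amine cycloisomerisation of alkynyl ketones through allenyl ketones, Au/Ag-catalysed allenyl ketone-to-furan cyclisation, and gold isomerisation of alkynes to allenes with pendant-base phosphines.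

Step 3
Reactants: 5 15-(furan-2-yl)pentadecan-1-ol
Product: 6 15-(furan-2-yl)pentadecyl 4-methylbenzenesulfonate
Conditions: TsCl (1.3 equiv), Et3N (2 equiv), DMAP (5 mol %), CH2Cl2, 0 °C → rt
Reagents that add atoms: p-toluenesulfonyl chloride (TsCl), Cc1ccc(cc1)S(=O)(=O)Cl
Why: DMAP-catalysed O-sulfonylation of the primary alcohol under basic conditions, which the acid-sensitive 2-alkylfuran tolerates.

Step 4
Reactants: 6 15-(furan-2-yl)pentadecyl 4-methylbenzenesulfonate; 7 lithium acetylide–ethylenediamine complex
Product: 8 2-(heptadec-16-yn-1-yl)furan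
Conditions: 7 (3 equiv), DMSO–THF (3:1), rt
Reagents that add atoms: none
Why: SN2 alkylation of acetylide on a primary tosylate in a dipolar aprotic solvent; the furan C–H bonds are far less acidic than acetylene, and room temperature avoids base-induced alkyne migration.

Step 5
Reactants: 8 2-(heptadec-16-yn-1-yl)furan; 9 hex-5-ynoic acid
Product: 10 23-(furan-2-yl)tricosa-5,7-diynoic acid
Conditions: 9 (5 equiv), CuCl (20 mol %), TMEDA (6 equiv), O2 (1 atm), acetone, rt, dark; dilute HCl work-up
Reagents that add atoms: none
Why: Glaser–Hay oxidative heterocoupling, in which the fivefold excess of cheap 9 channels 8 statistically (about 5/6) into the cross-coupled 1,3-diyne, and the polar diacid homodimer of 9 and the neutral homodimer of 8 are removed by chromatography.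

**Compound list**
1 | hexadecanolide (oxacycloheptadecan-2-one) | O=C1CCCCCCCCCCCCCCCO1 | starting material
2 | 1-propynyllithium | [Li]C#CC | starting material
3 | 19-hydroxynonadec-2-yn-4-one | CC#CC(=O)CCCCCCCCCCCCCCCO | intermediate
4 | 19-hydroxynonadeca-1,2-dien-4-one (allenyl ketone, not isolated) | C=C=CC(=O)CCCCCCCCCCCCCCCO | intermediate
5 | 15-(furan-2-yl)pentadecan-1-ol | OCCCCCCCCCCCCCCCc1ccco1 | intermediate
6 | 15-(furan-2-yl)pentadecyl 4-methylbenzenesulfonate | Cc1ccc(cc1)S(=O)(=O)OCCCCCCCCCCCCCCCc1ccco1 | intermediate
7 | lithium acetylide–ethylenediamine complex | [Li+].[C-]#C.NCCN | starting material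
8 | 2-(heptadec-16-yn-1-yl)furan | C#CCCCCCCCCCCCCCCCc1ccco1 | intermediate
9 | hex-5-ynoic acid | C#CCCCC(=O)O | starting material
10 | 23-(furan-2-yl)tricosa-5,7-diynoic acid | O=C(O)CCCC#CC#CCCCCCCCCCCCCCCCc1ccco1 | target

**Step count**
Total steps: 5. Longest linear sequence: 5 (1 → 3 → 5 → 6 → 8 → 10).

**Three steps most likely to fail**

Step 2 (the proposed new method). The soft γ-deprotonation may be slow on a conjugated ynone, or the terminal allenyl ketone may oligomerise. The fallback is a Paal–Knorr approach by known chemistry; it sets out from lactone 1 and comes back to the route at 5. Lactone 1 is opened with MeNH(OMe)·HCl and i-PrMgCl in THF at −10 °C to give 16-hydroxy-N-methoxy-N-methylhexadecanamide F1. Excess commercial (1,3-dioxan-2-ylethyl)magnesium bromide (3 equiv, THF, 0 °C → rt) converts it into the keto acetal 1-(1,3-dioxan-2-yl)-18-hydroxyoctadecan-3-one F2. Brief heating with p-TsOH in wet acetone unmasks the 4-oxo-aldehyde, which cyclodehydrates to furan 5.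

Step 1. Double addition or incomplete conversion of the macrolactone is possible. The fallback changes the carbonyl oxidation level; it sets out from 1 and comes back at 3. DIBAL-H (1.1 equiv, CH2Cl2, −78 °C) reduces 1 to 16-hydroxyhexadecanal F3. 1-Propynylmagnesium bromide (2.5 equiv, THF, 0 °C) adds to give (±)-nonadec-2-yne-4,19-diol F4. Activated MnO2 (CH2Cl2, rt) oxidises only the propargylic alcohol and returns ynone 3.

Step 5. The statistical heterocoupling may give poor separation or too much homodimer of 8. The fallback is a directed Cadiot–Chodkiewicz coupling; it sets out from 9 (with 8) and comes back at 10. Acid 9 is brominated at the alkyne terminus with KOBr (Br2, aq. KOH, 0 °C) to give 6-bromohex-5-ynoic acid F5. This is coupled with 8 (CuCl 10 mol %, NH2OH·HCl, n-BuNH2, H2O–THF–MeOH, 0 °C) to give 10 selectively.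

**Further compounds**
F1 | step 2 | 16-hydroxy-N-methoxy-N-methylhexadecanamide | CON(C)C(=O)CCCCCCCCCCCCCCCO
F2 | step 2 | 1-(1,3-dioxan-2-yl)-18-hydroxyoctadecan-3-one | OCCCCCCCCCCCCCCCC(=O)CCC1OCCCO1
F3 | step 1 | 16-hydroxyhexadecanal | O=CCCCCCCCCCCCCCCCO
F4 | step 1 | (±)-nonadec-2-yne-4,19-diol | CC#CC(O)CCCCCCCCCCCCCCCO
F5 | step 5 | 6-bromohex-5-ynoic acid | BrC#CCCCC(=O)O
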